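Readings and results are calculated on assumed constants; scatter was added.

- The ratio [G]/[J] in the charge was what I compared first: autumn stood at 0.675, spring at 2.37, ochre at 1.00 and amber at 3.75, while [J] stayed at 0.800 M.

| flask | G | J | remark | time |
|---|---|---|---|---|
| autumn | 0.54 M | 0.80 M | run made earlier |  |
| spring | 1.9 M | 0.80 M | run made earlier |  |
| ochre | 0.80 M | 0.800 M |  | 3.0 min |
| amber | 3.0 M | 0.800 M |  | 0.80 min |

| run | time / s | X / % | G / % |
|---|---|---|---|
| autumn | 10.0 | 3 | 12 |
| autumn | 25.0 | 16 | 4 |
| autumn | 40.0 | 19 | 1 |
| autumn | 60.0 | 22 | 3 |
| autumn | 90.0 | 23 | 1 |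
| autumn | 120 | 23 | 1 |
| spring | 10.0 | 5 | 12 |
| spring | 25.0 | 16 | 0 |
| spring | 40.0 | 20 | 0 |
| spring | 60.0 | 23 | 0 |
| spring | 90.0 | 26 | 1 |
| spring | 120 | 29 | 0 |

(each reading ± 2 percentage points)

- which of the two ends with the higher amount of X, in percent of the G charged ("neither" if they lie within 2 percentage points) (ochre / amber / neither)
- X at the end, in percent of the G charged, ochre
- X at the end, in percent of the G charged, amber

- the numbers in the tables scatter by 2 percentage points (one standard deviation)
- a reading or a percentage of X counts all its forms, free or not
- a reading of G is of its free form alone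

- The first setting I turned by hand was the amount of G. From autumn to spring, X at 120 s rose from 23% to 29%, so I assumed a straight line of 3.5 percentage points per unit of the ratio, a reading that carries the scatter of 2 points.
- Autumn's X read 23% at 90.0 s and 23% at 120 s, and its gap to that last reading at 25.0 s gave an exponential approach time of 21.0 s. For ochre I multiplied the line's late value, 24.1%, by the fraction of the approach reached in its own 3.0 min, which gave 24.1%.
- The same line gave amber a late value of 33.9%, but the second setting, time, stops amber at 0.80 min, while spring was still climbing.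
- So I went round once more. I defined the loading factor, amber's late X divided by spring's late X, as 1.17, and multiplied it by spring's X interpolated at that time, 21.2%. This gave amber 24.7%.
- My values, each reckoned for its own flask and time, ochre at 3.0 min and amber at 0.80 min, lay 0.60 points apart, less than the margin of 2 points, so I expected neither to end higher.
- The forecast gave 25% for ochre and 20% for amber, hence ochre, noting “Amber is stopped at 48 s, still on the rise”.
- Ochre gave 22.5% and amber 22.6%, so the answer was neither.

    G → Z (k = 0.200 s⁻¹)
    Z ⇌ X (K = 16.0, k = 0.0120 s⁻¹)
    Z ⇌ D (K = 2.20, k = 0.00630 s⁻¹)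
    Z + J → Q (k = 0.0310 M⁻¹ s⁻¹)
    Z → L (k = 0.0130 s⁻¹)
    G + X ⇌ E, settled at all times (K = 0.430 M⁻¹)

- Amber at 0.800 min still held 19.0% of Z, the intermediate, against 0.957% in ochre at 3.00 min. Amber's X divided by spring's interpolated X came to 1.07, against my loading factor of 1.17. I then applied that factor to the neighbouring amber flask read at 80 s, where spring's interpolated X was 25.0%. That made 29.2%, and the neighbour gave 26.6%.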